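Retrosynthetic overview
1. Feature used: in ring B the methyl-bearing C8 and C10 flank C9, with C6 para to C9. This is the pattern of 2,6-dimethylphenol oxidised at its para carbon. C1–C4, with both C4 methyls and O3, are the carbons of the silyl enol ether of isopropyl vinyl ketone.
2. Last bonds made: the C3–O tiglate ester, then the C11–O aryl ether. The trans-diaxial pair 8-OH / 9-CH2X comes from a C8–C9–C11 cyclopropane opened by divalent mercury with inversion at C8.
3. The cyclopropane comes from an 8-ene. The 8-ene and the trans ring fusion both come from the ring-B ene-dione through enol triflates at C9 and C6: formate reduction, then hydrogen-atom-transfer hydrogenation of C5=C6.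
4. Key disconnection: C4–C5 and C1–C10, an enantioselective Diels–Alder reaction that desymmetrises the prochiral 2,6-dimethylquinone monoketal.
5. Ring order: ring B (bought as the phenol), ring A (step 3), a transient cyclopropane (made in step 9, opened in step 13). The coumarin rings are bought.

Key step: step 3

Numbering: drimane numbering is used (ring A = C1–C5, C10; ring B = C5–C10; C11 on C9; C12 = methyl on C8; C13/C14 = methyls on C4; C15 = methyl on C10). Compounds that still lack C11 are named as 11-nordrimanes.
Assumption: the dienone has no α-C–H for the usual C–H···O contact with the catalyst, so the sense of induction cannot be read from known cases; the catalyst from (S)-diphenylprolinol is written, and its equally available mirror image would be taken if the adduct formed as the antipode.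

Step 1
Reactants: 1 4-methoxy-2,6-dimethylphenol
Product: 2 4,4-dimethoxy-2,6-dimethylcyclohexa-2,5-dien-1-one (achiral, two symmetry-related enone units)
Conditions: PhI(OAc)2, MeOH, 0 °C → rt
Reagents that add atoms: methanol, CO
Why: Oxidative dearomatisation of a para-alkoxyphenol with a hypervalent iodine diacetate: the phenoxenium-type intermediate is captured by methanol at the methoxy-bearing para carbon, which is the standard one-step entry to quinone monoketals, and no stereocentre is formed.

Step 2
Reactants: 3 4-methylpent-1-en-3-one (isopropyl vinyl ketone)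
Product: 4 3-(tert-butyldimethylsilyloxy)-4-methylpenta-1,3-diene
Conditions: TBSOTf, Et3N, Et2O, 0 °C
Reagents that add atoms: tert-butyldimethylsilyl trifluoromethanesulfonate, CC(C)(C)[Si](C)(C)OS(=O)(=O)C(F)(F)F
Why: Soft enolisation and O-silylation (silyl triflate plus tertiary amine): the isopropyl methine is the only enolisable position and the new alkene terminus carries two identical methyls, so a single 2-silyloxydiene without regio- or geometrical isomers should result.

Step 3
Reactants: 2 4,4-dimethoxy-2,6-dimethylcyclohexa-2,5-dien-1-one; 4 3-(tert-butyldimethylsilyloxy)-4-methylpenta-1,3-diene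
Product: 5 (5S,10R)-3-(tert-butyldimethylsilyloxy)-6,6-dimethoxy-11-nordrima-2,7-dien-9-one (cis-fused: H-5 and C15 on the same face; C10 as in the target)
Conditions: (S)-3,3-diphenyl-1-(o-tolyl)tetrahydropyrrolo[1,2-c][1,3,2]oxazaborole (20 mol %) + HN(SO2CF3)2 (18 mol %), CH2Cl2, −78 → −20 °C
Reagents that add atoms: none
Why: Proposed new method: the cationic boron Lewis acid binds the only carbonyl of 2 (C9), which makes the unsubstituted C5 the electrophilic end of each α-methyl enone, so the nucleophilic enol-ether terminus C4 of 4 bonds to C5 and the vinyl terminus C1 to the methyl-bearing C10, either in one strongly asynchronous [4+2] event or as a Mukaiyama–Michael addition followed by Michael closure of the boron enolate onto the silyloxyallyl cation. The closest known reaction types are oxazaborolidinium-catalysed Diels–Alder reactions of 2-silyloxydienes with quinones and cyclic enones, Diels–Alder additions of silyloxydienes to quinone monoketals, and strong-acid-promoted annulations of hindered 2-silyloxydienes with hindered enones; catalytic selection between the enantiotopic alkene faces of a 2,6-disubstituted quinone monoketal has not been shown. Ring A closes as a six-membered carbocycle by suprafacial [4+2] addition on the alkene (a 6-endo-trig attack of C10 on C1 in the stepwise variant) and keeps the C2=C3 silyl enol ether. C10 is controlled by the catalyst, which sits on one of the two homotopic lone pairs of the C9 oxygen, covers one face of the flat dienone with a phenyl group of the prolinol and crowds the nearer alkene with its o-tolyl group, so that one alkene-and-face combination is left open; C5 is controlled by C10, because both bonds form on the same face and give the cis fusion. The step needs regio-, enantio- and mono-selectivity: regiochemistry is secured by the single carbonyl and by pairing the hindered CMe2 terminus with the CH carbon, endo/exo selectivity is irrelevant because neither diene terminus becomes a stereocentre, and a second addition is unlikely because the remaining enone of 5 lies between a quaternary carbon and the ketal in a folded cis-decalin. A slight deficit of HN(SO2CF3)2 relative to the oxazaborolidine keeps free acid low and so limits ketal ionisation and the racemic pathway through silyl triflimide.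

Step 4
Reactants: 5 (5S,10R)-3-(tert-butyldimethylsilyloxy)-6,6-dimethoxy-11-nordrima-2,7-dien-9-one
Product: 6 (5S,10R)-11-nordrim-7-ene-3,6,9-trione (cis-fused)
Conditions: 1 M HCl, THF, 0 °C → rt
Reagents that add atoms: water, O
Why: Acid hydrolysis of a silyl enol ether and of a dimethyl ketal unmasks the C3 and C6 ketones in one operation; partial epimerisation at C5 through the C6 enol is harmless because C5 becomes trigonal in step 6, and base is avoided because the free C3 ketone would open a retro-Michael path (C1–C10 cleavage) towards an aromatic hydroquinone.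

Step 5
Reactants: 6 (5S,10R)-11-nordrim-7-ene-3,6,9-trione
Product: 7 (5S,10R)-3,3-ethylenedioxy-11-nordrim-7-ene-6,9-dione (cis-fused)
Conditions: TMSOCH2CH2OTMS, TMSOTf (5 mol %), CH2Cl2, −78 → −20 °C
Reagents that add atoms: 1,2-bis(trimethylsilyloxy)ethane, C[Si](C)(C)OCCO[Si](C)(C)C
Why: Aprotic dioxolanation catalysed by a silyl triflate is known to take a saturated ketone in preference to conjugated ones, and here the two ene-dione carbonyls are also electron-poor and more hindered, so only C3 is masked, which removes the acidic C2 hydrogens and the retro-Michael path before strong base is used.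

Step 6
Reactants: 7 (5S,10R)-3,3-ethylenedioxy-11-nordrim-7-ene-6,9-dione
Product: 9 (10R)-3,3-ethylenedioxy-9-oxo-11-nordrima-5,7-dien-6-yl trifluoromethanesulfonate, via potassium C5=C6 enolate 8 (not isolated)
Conditions: KN(SiMe3)2, THF, −78 °C; then N-(5-chloropyridin-2-yl)bis(trifluoromethanesulfonimide), −78 → 0 °C
Reagents that add atoms: N-(5-chloropyridin-2-yl)bis(trifluoromethanesulfonimide), O=S(=O)(N(c1ccc(Cl)cn1)S(=O)(=O)C(F)(F)F)C(F)(F)F; KN(SiMe3)2, C[Si](C)(C)[N-][Si](C)(C)C.[K+] (potassium only in 8)
Why: Kinetic α′-deprotonation of an enone followed by O-sulfonylation of the enolate: H-5 is the only hydrogen α to C6 (C7 is vinylic) and C9 has no α-hydrogen at all, low temperature and a hindered amide disfavour the slower γ-deprotonation of C12, so the enol triflate should be C5=C6, which deletes the cis-configured C5 and prepares its correction.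

Step 7
Reactants: 9 (10R)-3,3-ethylenedioxy-9-oxo-11-nordrima-5,7-dien-6-yl trifluoromethanesulfonate
Product: 11 (10R)-3,3-ethylenedioxy-11-nordrima-5,8-diene-6,9-diyl bis(trifluoromethanesulfonate), via lithium C8=C9 enolate 10 (not isolated)
Conditions: LiBH(s-Bu)3, THF, −78 °C; then N-(5-chloropyridin-2-yl)bis(trifluoromethanesulfonimide), −78 → 0 °C
Reagents that add atoms: N-(5-chloropyridin-2-yl)bis(trifluoromethanesulfonimide), O=S(=O)(N(c1ccc(Cl)cn1)S(=O)(=O)C(F)(F)F)C(F)(F)F; LiBH(s-Bu)3, [Li+].CCC(C)[BH-](C(C)CC)C(C)CC (lithium only in 10)
Why: Conjugate hydride reduction with in situ enolate triflation, as practised on α-methylcyclohexenones: the bulky borohydride avoids the neopentyl C9 carbonyl and the fully substituted C5 and adds to C7, and the regiodefined C8=C9 enolate is fixed as the second enol triflate while the vinylic C6 triflate is inert to hydride at low temperature.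

Step 8
Reactants: 11 (10R)-3,3-ethylenedioxy-11-nordrima-5,8-diene-6,9-diyl bis(trifluoromethanesulfonate)
Product: 12 3,3-ethylenedioxy-11-nordrima-5,8-diene (C10 unchanged in space)
Conditions: Pd(OAc)2 (10 mol %), PPh3 (20 mol %), HCO2H, n-Bu3N, DMF, 60 °C
Reagents that add atoms: none
Why: Palladium-catalysed formate reduction of enol triflates (oxidative addition to zerovalent palladium, decarboxylation of bound formate, C–H reductive elimination) replaces both C–O bonds by C–H without moving the alkenes, the quaternary C10 rules out aromatisation of the 1,4-diene, and the buffered medium spares the dioxolane.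

Step 9
Reactants: 12 3,3-ethylenedioxy-11-nordrima-5,8-diene
Product: 13 3,3-ethylenedioxy-8,11-cyclodrim-5-ene (cyclopropane C8–C9–C11 with C11 on the face opposite C15)
Conditions: Et2Zn, CH2I2, CH2Cl2, 0 °C → rt
Reagents that add atoms: diiodomethane, C(I)I
Why: Simmons–Smith cyclopropanation (diethylzinc variant) is a concerted syn addition, so C8 and C9 are set together by the face of attack, which is the one opposite the pseudo-axial C15 methyl and places C11 trans to it as in the target; C8=C9 reacts in preference to C5=C6 because the latter is flanked by the two quaternary carbons C4 and C10 and is shielded on both faces by their methyls.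

Step 10
Reactants: 13 3,3-ethylenedioxy-8,11-cyclodrim-5-ene
Product: 14 3,3-ethylenedioxy-8,11-cyclodrimane (trans-fused: H-5 on the face opposite C15)
Conditions: Mn(dpm)3 (dpm = 2,2,6,6-tetramethylheptane-3,5-dionate, 15 mol %), PhSiH3, t-BuOOH, i-PrOH, rt
Reagents that add atoms: none
Why: Metal-hydride hydrogen-atom-transfer hydrogenation: the manganese hydride delivers a hydrogen atom to the accessible C6, and the tertiary C5 radical takes up the second hydrogen on the face not covered by C15 and the axial C4 methyl, which gives the trans-decalin usually obtained by this method where hydrogenation on a metal surface would be blocked by the two quaternary neighbours; the cyclopropane is not adjacent to the radical and stays closed.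

Step 11
Reactants: 14 3,3-ethylenedioxy-8,11-cyclodrimane
Product: 15 8,11-cyclodriman-3-one (trans-fused)
Conditions: 1 M HCl, THF, rt
Reagents that add atoms: water, O
Why: Acid-catalysed hydrolysis of the dioxolane; C4 is quaternary so no stereocentre can epimerise, and an alkyl-substituted cyclopropane tolerates dilute aqueous acid at room temperature.

Step 12
Reactants: 15 8,11-cyclodriman-3-one
Product: 16 (3R)-8,11-cyclodriman-3-ol (equatorial OH, on the same face as C15)
Conditions: NaBH4, MeOH, 0 °C
Reagents that add atoms: none
Why: Borohydride reduction of a 4,4-dimethyl-3-oxo trans-decalin proceeds by axial attack on the face opposite the axial C4 methyl and C15, as is well known for 3-oxotriterpenoids, and gives the equatorial alcohol (3R, oxygen on the same face as C15).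

Step 13
Reactants: 16 (3R)-8,11-cyclodriman-3-ol
Product: 18 11-(chloromercurio)drimane-3,8-diol (all five stereocentres arranged as in the target), via organomercury trifluoroacetate 17 (not isolated)
Conditions: Hg(OCOCF3)2, THF–H2O, 0 °C → rt; then sat. aq. NaCl
Reagents that add atoms: mercury bis(trifluoroacetate), O=C(O[Hg]OC(=O)C(F)(F)F)C(F)(F)F; water, O; sodium chloride, [Na+].[Cl-]
Why: Electrophilic ring opening of a cyclopropane by divalent mercury: the metal takes the unhindered methylene C11, the C11–C8 bond breaks because the tertiary C8 carries positive charge best, and water attacks C8 from the rear with inversion, as established for 1-methylbicyclo[4.1.0]heptanes, so that 8-OH ends up trans-diaxial to the untouched C9–C11 bond and C12 becomes equatorial, which is the relative configuration of the target.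

Step 14
Reactants: 18 11-(chloromercurio)drimane-3,8-diol
Product: 19 11-iododrimane-3,8-diol (stereocentres unchanged)
Conditions: I2, CH2Cl2, rt
Reagents that add atoms: iodine, [I][I]
Why: Iododemercuration: iodine cleaves the primary C–Hg bond and leaves the two free hydroxy groups and all stereocentres untouched, C11 being a methylene so that the mechanism (radical or polar) has no stereochemical consequence.

Step 15
Reactants: 19 11-iododrimane-3,8-diol; 20 umbelliferone (7-hydroxycoumarin)
Product: 21 (3R,5S,8R,9S,10R)-11-(2-oxo-2H-chromen-7-yloxy)drimane-3,8-diol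
Conditions: Cs2CO3, DMF, 60 °C
Reagents that add atoms: none
Why: Williamson ether synthesis: the caesium phenoxide of 20 displaces the primary iodide by SN2, carbonate is too weak to deprotonate the C3 and C8 alcohols, and oxetane formation is excluded because 8-OH and C11 are anti-periplanar across C8–C9.

Step 16
Reactants: 21 (3R,5S,8R,9S,10R)-11-(2-oxo-2H-chromen-7-yloxy)drimane-3,8-diol; 22 tiglic acid
Product: 24 target CNP0189964.3 = (3R,5S,8R,9S,10R)-8-hydroxy-11-(2-oxo-2H-chromen-7-yloxy)driman-3-yl (E)-2-methylbut-2-enoate, via tigloyl trichlorobenzoyl anhydride 23 (not isolated)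
Conditions: 22, 2,4,6-Cl3C6H2COCl, Et3N, toluene, rt; then 21, DMAP, 60 °C
Reagents that add atoms: 2,4,6-trichlorobenzoyl chloride, O=C(Cl)c1c(Cl)cc(Cl)cc1Cl (its acyl group is carried only by 23)
Why: Yamaguchi esterification: the mixed anhydride activated by DMAP acylates the equatorial secondary 3-OH, whereas the axial tertiary 8-OH is inert under these conditions, and the thermodynamically preferred E geometry of the tiglate is retained.

Compound list
1 | 4-methoxy-2,6-dimethylphenol | COc1cc(C)c(O)c(C)c1 | starting material
2 | 4,4-dimethoxy-2,6-dimethylcyclohexa-2,5-dien-1-one | COC1(OC)C=C(C)C(=O)C(C)=C1 | intermediate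
3 | 4-methylpent-1-en-3-one | CC(C)C(=O)C=C | starting material
4 | 3-(tert-butyldimethylsilyloxy)-4-methylpenta-1,3-diene | C=CC(O[Si](C)(C)C(C)(C)C)=C(C)C | intermediate
5 | (5S,10R)-3-(tert-butyldimethylsilyloxy)-6,6-dimethoxy-11-nordrima-2,7-dien-9-one, cis-fused | CC(C)(C)[Si](C)(C)OC1=CC[C@]2(C)[C@@H](C(OC)(OC)C=C(C)C2=O)C1(C)C | intermediate
6 | (5S,10R)-11-nordrim-7-ene-3,6,9-trione, cis-fused | O=C1CC[C@]2(C)[C@@H](C(=O)C=C(C)C2=O)C1(C)C | intermediate
7 | (5S,10R)-3,3-ethylenedioxy-11-nordrim-7-ene-6,9-dione, cis-fused | C1COC2(O1)CC[C@]3(C)[C@@H](C(=O)C=C(C)C3=O)C2(C)C | intermediate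
8 | potassium C5=C6 enolate of 7 | C1COC2(O1)CC[C@]3(C)C(=C([O-])C=C(C)C3=O)C2(C)C.[K+] | intermediate
9 | (10R)-3,3-ethylenedioxy-9-oxo-11-nordrima-5,7-dien-6-yl trifluoromethanesulfonate | C1COC2(O1)CC[C@]3(C)C(=C(OS(=O)(=O)C(F)(F)F)C=C(C)C3=O)C2(C)C | intermediate
10 | lithium C8=C9 enolate from conjugate reduction of 9 | C1COC2(O1)CC[C@]3(C)C(=C(OS(=O)(=O)C(F)(F)F)CC(C)=C3[O-])C2(C)C.[Li+] | intermediate
11 | (10R)-3,3-ethylenedioxy-11-nordrima-5,8-diene-6,9-diyl bis(trifluoromethanesulfonate) | C1COC2(O1)CC[C@]3(C)C(=C(OS(=O)(=O)C(F)(F)F)CC(C)=C3OS(=O)(=O)C(F)(F)F)C2(C)C | intermediate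
12 | 3,3-ethylenedioxy-11-nordrima-5,8-diene | C1COC2(O1)CC[C@]3(C)C(=CCC(C)=C3)C2(C)C | intermediate
13 | 3,3-ethylenedioxy-8,11-cyclodrim-5-ene, C11 opposite C15 | C1COC2(O1)CC[C@]3(C)C(=CC[C@]4(C)C[C@H]34)C2(C)C | intermediate
14 | 3,3-ethylenedioxy-8,11-cyclodrimane, trans-fused | C1COC2(O1)CC[C@]3(C)[C@H](CC[C@]4(C)C[C@H]34)C2(C)C | intermediate
15 | 8,11-cyclodriman-3-one, trans-fused | O=C1CC[C@]2(C)[C@H](CC[C@]3(C)C[C@H]23)C1(C)C | intermediate
16 | (3R)-8,11-cyclodriman-3-ol, equatorial OH | O[C@@H]1CC[C@]2(C)[C@H](CC[C@]3(C)C[C@H]23)C1(C)C | intermediate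
17 | 11-(trifluoroacetoxymercurio)drimane-3,8-diol | O[C@@H]1CC[C@]2(C)[C@H](CC[C@@](C)(O)[C@@H]2C[Hg]OC(=O)C(F)(F)F)C1(C)C | intermediate
18 | 11-(chloromercurio)drimane-3,8-diol | O[C@@H]1CC[C@]2(C)[C@H](CC[C@@](C)(O)[C@@H]2C[Hg]Cl)C1(C)C | intermediate
19 | 11-iododrimane-3,8-diol | O[C@@H]1CC[C@]2(C)[C@H](CC[C@@](C)(O)[C@@H]2CI)C1(C)C | intermediate
20 | umbelliferone | O=c1ccc2ccc(O)cc2o1 | starting material
21 | (3R,5S,8R,9S,10R)-11-(2-oxo-2H-chromen-7-yloxy)drimane-3,8-diol | O[C@@H]1CC[C@]2(C)[C@H](CC[C@@](C)(O)[C@@H]2COc2ccc3ccc(=O)oc3c2)C1(C)C | intermediate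
22 | tiglic acid | C/C=C(\C)C(=O)O | starting material
23 | (E)-2-methylbut-2-enoic 2,4,6-trichlorobenzoic anhydride | C/C=C(\C)C(=O)OC(=O)c1c(Cl)cc(Cl)cc1Cl | intermediate
24 | CNP0189964.3, (3R,5S,8R,9S,10R)-8-hydroxy-11-(2-oxo-2H-chromen-7-yloxy)driman-3-yl tiglate | C/C=C(\C)C(=O)O[C@@H]1CC[C@]2(C)[C@H](CC[C@@](C)(O)[C@@H]2COc2ccc3ccc(=O)oc3c2)C1(C)C | target

Total step count: 16. Longest linear sequence: 15 (steps 1 and 3–16). Diene 4 is made in one side step; 20 and 22 enter as bought.

Steps most likely to fail

**Step 3.**
- What may go wrong: no turnover, because two centres flanked by quaternary carbons have to be joined; ionisation of the dimethyl ketal by the strong acid; a racemic background reaction carried by silyl triflimide; or weak discrimination between the two enantiotopic alkene faces.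
- Fallback: auxiliary control plus separation of diastereomers. It sets out from 2 and 4 and comes back at 6.
- Compound 2 is transketalised with (R,R)-hydrobenzoin (BF3·OEt2, DME, rt). This gives the C2-symmetric (2R,3R)-7,9-dimethyl-2,3-diphenyl-1,4-dioxaspiro[4.5]deca-6,9-dien-8-one F1. Its dioxolane resists ionisation and makes the two alkene/face pairs diastereotopic, the known way in which chiral quinone monoketals direct additions.
- Annulation with 4 under HN(SO2CF3)2 (5 mol %, CH2Cl2, −40 °C) is the stepwise Mukaiyama–Michael/Michael process known for hindered silyloxydiene–enone pairs. It should give the cis adduct with C10 as in 5, hydrobenzoin-ketal adduct F2, beside its C5,C10-diastereomer F3.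
- The two are separated by chromatography or crystallisation, so enantiopurity no longer depends on the selectivity. F2 is then hydrolysed (CF3CO2H–H2O, CH2Cl2) to 6.

**Step 9.**
- What may go wrong: slow methylene transfer to the alkene next to the quaternary C10, so that attack on C5=C6 or double cyclopropanation competes.
- Fallback: the two alkenes are never present together. It sets out from 9 and comes back at 14.
- Formate reduction of 9 alone (Pd(OAc)2, PPh3, HCO2H, n-Bu3N, DMF) gives 3,3-ethylenedioxy-11-nordrima-5,7-dien-9-one F4.
- LiBH(s-Bu)3 adds hydride to C7. The resulting lithium C8=C9 enolate F5 is trapped with the pyridyl triflimide as 3,3-ethylenedioxy-11-nordrima-5,8-dien-9-yl triflate F6.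
- Hydrogen-atom-transfer hydrogenation under the conditions of step 10 should reduce only C5=C6, because the tetrasubstituted, electron-poor enol triflate is a poor hydrogen-atom acceptor. This gives the trans-fused 3,3-ethylenedioxy-11-nordrim-8-en-9-yl triflate F7.
- A second formate reduction gives trans-fused 3,3-ethylenedioxy-11-nordrim-8-ene F8. Its single alkene is cyclopropanated (Et2Zn, CH2I2) opposite C15 to give 14.

**Step 15.**
- What may go wrong: very slow SN2 displacement at the axial, doubly β-branched C11, with elimination towards the exocyclic alkene or fragmentation across C8–C9 taking over on heating.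
- Fallback: the O–aryl bond is made instead of the C11–O bond. It sets out from 18 and comes back at 21.
- Oxidative demercuration of 18 (NaBH4, O2, DMF) gives drimane-3,8,11-triol F9 with unchanged stereocentres.
- Palladium-catalysed C–O cross-coupling joins its primary hydroxy group to commercial 7-bromocoumarin (O=c1ccc2ccc(Br)cc2o1) and gives 21. Conditions: Pd(OAc)2, 2-(di-tert-butylphosphino)-3-methoxy-6-methyl-2',4',6'-triisopropylbiphenyl, Cs2CO3, toluene, 90 °C.
- The hindered carbon is then no longer the reaction centre, and the secondary and tertiary alcohols couple far more slowly.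

Further compounds
F1 | step 3 | (2R,3R)-7,9-dimethyl-2,3-diphenyl-1,4-dioxaspiro[4.5]deca-6,9-dien-8-one | CC1=CC2(C=C(C)C1=O)O[C@H](c1ccccc1)[C@@H](c1ccccc1)O2
F2 | step 3 | cis adduct with C5 and C10 as in 5, C6 masked as (R,R)-hydrobenzoin ketal | CC(C)(C)[Si](C)(C)OC1=CC[C@]2(C)[C@@H](C3(O[C@H](c4ccccc4)[C@@H](c4ccccc4)O3)C=C(C)C2=O)C1(C)C
F3 | step 3 | C5,C10-diastereomer of F2 (separated and discarded) | CC(C)(C)[Si](C)(C)OC1=CC[C@@]2(C)[C@H](C3(O[C@H](c4ccccc4)[C@@H](c4ccccc4)O3)C=C(C)C2=O)C1(C)C
F4 | step 9 | 3,3-ethylenedioxy-11-nordrima-5,7-dien-9-one | C1COC2(O1)CC[C@]3(C)C(=CC=C(C)C3=O)C2(C)C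
F5 | step 9 | lithium C8=C9 enolate from conjugate reduction of F4 | C1COC2(O1)CC[C@]3(C)C(=CCC(C)=C3[O-])C2(C)C.[Li+]
F6 | step 9 | 3,3-ethylenedioxy-11-nordrima-5,8-dien-9-yl trifluoromethanesulfonate | C1COC2(O1)CC[C@]3(C)C(=CCC(C)=C3OS(=O)(=O)C(F)(F)F)C2(C)C
F7 | step 9 | trans-fused 3,3-ethylenedioxy-11-nordrim-8-en-9-yl trifluoromethanesulfonate | C1COC2(O1)CC[C@]3(C)[C@H](CCC(C)=C3OS(=O)(=O)C(F)(F)F)C2(C)C
F8 | step 9 | trans-fused 3,3-ethylenedioxy-11-nordrim-8-ene | C1COC2(O1)CC[C@]3(C)[C@H](CCC(C)=C3)C2(C)C
F9 | step 15 | drimane-3,8,11-triol, stereocentres arranged as in 21 | O[C@@H]1CC[C@]2(C)[C@H](CC[C@@](C)(O)[C@@H]2CO)C1(C)C
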